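**Strategy**

Daucane numbering: C1 quaternary ring-fusion carbon, C5 ring-fusion CH, C4 carbinol, C6 and C10 the ester-bearing carbons. The seven-membered ring is opened at C8–C9 and at the fusion bond C1–C5, which unfolds both rings into one chain. The key step is an intramolecular (4+3) cycloaddition of a 2-ethoxyallyl cation (C9–C10–C1) with a 2-siloxydiene (C5=C6–C7=C8) across the C2–C3–C4 tether: it exploits the oxygens on C10 and C6 of the seven-membered ring, closes cyclopentane and cycloheptane together and sets C1 and C5. The precursor is a chain carrying a temporary dioxasiline ring, built from (S)-terpinen-4-ol, which supplies C4 with its isopropyl group.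

Key step: step 6

Assumption: (S)-(+)-terpinen-4-ol is used in enantiopure form; its carbinol carbon becomes C4 unchanged, so its enantiomeric purity sets that of the target.

**Route**

Step 1
Reactants: 1 (S)-(+)-terpinen-4-ol
Product: 3 (S)-3-hydroxy-6-oxo-3-(propan-2-yl)heptanal, via ozonide 2 (not isolated)
Conditions: O3, CH2Cl2, −78 °C; then Me2S, −78 °C to rt; used crude
Reagents that add atoms: ozone, [O-][O+]=O
Why: Ozonolysis with reductive work-up cleaves the only alkene to the keto aldehyde, leaving the carbinol centre untouched, so that the aldehyde carbon becomes C6 and the acetyl group becomes C1 with its methyl.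

Step 2
Reactants: 3 (S)-3-hydroxy-6-oxo-3-(propan-2-yl)heptanal; 4 (E)-1-bromoprop-1-ene
Product: 5 (5S,8E)-5,7-dihydroxy-5-(propan-2-yl)dec-8-en-2-one (both C7 epimers)
Conditions: CrCl2 (4 equiv), NiCl2 (2 mol %), DMF, rt
Reagents that add atoms: none
Why: Nozaki–Hiyama–Kishi alkenylation should add only to the aldehyde (ketone and free tertiary hydroxyl tolerated) with retention of the E geometry; the new carbinol centre forms as a mixture that the next step erases.

Step 3
Reactants: 5 (5S,8E)-5,7-dihydroxy-5-(propan-2-yl)dec-8-en-2-one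
Product: 6 (5S,8E)-5-hydroxy-5-(propan-2-yl)dec-8-ene-2,7-dione
Conditions: MnO2, CH2Cl2, rt
Reagents that add atoms: none
Why: Allylic alcohol oxidation with MnO2 should convert the secondary allylic alcohol to the β-hydroxy enone without touching the tertiary alcohol.

Step 4
Reactants: 6 (5S,8E)-5-hydroxy-5-(propan-2-yl)dec-8-ene-2,7-dione
Product: 7 (4R)-2,2-di-tert-butyl-4-(3-oxobutyl)-4-(propan-2-yl)-6-[(E)-prop-1-en-1-yl]-4H-1,3,2-dioxasiline
Conditions: t-Bu2Si(OTf)2 (1.05 equiv), Et3N, CH2Cl2, −78 to 0 °C
Reagents that add atoms: di-tert-butylsilyl bis(trifluoromethanesulfonate), CC(C)(C)[Si](OS(=O)(=O)C(F)(F)F)(OS(=O)(=O)C(F)(F)F)C(C)(C)C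
Why: Silylation of the tertiary hydroxyl followed by intramolecular O-silylation of the enone carbonyl and deprotonation at C5 (soft enolisation with a silyl triflate) should close a six-membered cyclic silyl dienol ether that fixes the enol ether geometry and ties O4 to O6, while the remote methyl ketone, which would need a seven-membered ring, stays free.

Step 5
Reactants: 7 the dioxasiline methyl ketone; 8 ethyl vinyl ether
Product: 11 (4R)-2,2-di-tert-butyl-4-[4-ethoxy-3-methyl-3-(trimethylsilyloxy)pent-4-en-1-yl]-4-(propan-2-yl)-6-[(E)-prop-1-en-1-yl]-4H-1,3,2-dioxasiline (both epimers at the silyloxy carbon), via 1-ethoxyvinyllithium 9 (not isolated), via lithium alkoxide 10 (not isolated)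
Conditions: 8, t-BuLi, THF, −78 to 0 °C; then 7, −78 °C; then Me3SiCl, −78 to 0 °C
Reagents that add atoms: chlorotrimethylsilane, C[Si](C)(C)Cl
Why: 1,2-Addition of the α-alkoxyvinyllithium (an acyl anion equivalent) to the methyl ketone and O-silylation of the alkoxide in the same flask should give the ionisable 2-ethoxyallyl silyl ether; the new carbinol centre is a mixture but becomes planar in the next step.

Step 6
Reactants: 11 the 2-ethoxyallyl silyl ether
Product: 13 (1S,4R,5R,8S)-4-hydroxydaucane-6,10-dione, via tricyclic silylene enol ether 12 (not isolated)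
Conditions: Me3SiOTf (10 mol %), 2,6-di-tert-butyl-4-methylpyridine (20 mol %), CH2Cl2, −78 °C; then HF·pyridine, THF, −78 to 0 °C
Reagents that add atoms: none
Why: Me3SiOTf silylates the tertiary silyl ether oxygen, hexamethyldisiloxane leaves and a 2-ethoxyallyl cation (C9–C10–C1) forms, which adds across the termini of the tethered 2-siloxydiene in an asynchronous (4+3) cycloaddition with C1–C5 bonding ahead of C9–C8; the O-ethyl oxocarbenium ion is then de-ethylated by the disiloxane, which returns the silyl triflate, and HF·pyridine removes the silylene to unveil the C6 ketone and the C4 hydroxyl. The closest known reaction type is the Lewis-acid-promoted intramolecular (4+3) cycloaddition of 2-alkoxyallyl (oxyallyl-type) cations with tethered 1,3-dienes. The cyclopentane closes in a 5-exo sense by bonding of the cation terminus C1 to the diene terminus C5 through the three-carbon tether, and the cycloheptenone closes as the seven-membered cycloadduct ring by bonding of C9 to the far diene terminus C8. C5 is controlled by the dioxasiline ring, because the tether can deliver C1 only to the face of C5 syn to C3, which puts H5 cis to the isopropyl group and O4 cis to C6; C1 is controlled by the extended arrangement of the cation over the diene, in which the ethoxy-bearing C10 points away from the silylene and only the methyl group lies over the diene, which should give the trans ring fusion (methyl anti to H5); C8 follows from suprafacial addition to the E-propenyl group and is erased in step 9. The step needs (4+3) rather than (3+2) closure and trans rather than cis fusion; the E,E-diene that can reach the s-cis form, the strain of a five-membered closure onto the dioxasiline carbon C6, and the bulk of the di-tert-butylsilylene beneath the compact transition state should secure them.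

Step 7
Reactants: 13 (1S,4R,5R,8S)-4-hydroxydaucane-6,10-dione
Product: 14 (1S,4R,5S,6S,8S)-4,6-dihydroxydaucan-10-one
Conditions: Me4NBH(OAc)3, MeCN/AcOH, −30 °C
Reagents that add atoms: none
Why: In this hydroxyl-directed (Evans–Saksena) reduction the C4 hydroxyl exchanges onto boron and delivers hydride intramolecularly to the face of the C6 ketone that it overhangs, which should give the 6S carbinol (hydroxyl anti to the C4 branch), while the C10 ketone, trans to O4 across the cyclopentane and not reduced by this reagent without direction, stays.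

Step 8
Reactants: 14 (1S,4R,5S,6S,8S)-4,6-dihydroxydaucan-10-one; 15 4-(tert-butyldimethylsilyloxy)benzoic acid
Product: 17 (1S,4R,5S,6S,8S)-4-hydroxy-10-oxodaucan-6-yl 4-(tert-butyldimethylsilyloxy)benzoate, via O-acylisourea 16 (not isolated)
Conditions: DCC, DMAP (cat.), CH2Cl2, 0 °C to rt
Reagents that add atoms: none
Why: Steglich esterification should acylate the secondary C6 hydroxyl only, since the tertiary C4 hydroxyl is too hindered to react.

Step 9
Reactants: 17 the 6-aroyloxy ketone
Product: 18 (1S,4R,5S,6S)-4-hydroxy-10-oxodauc-8-en-6-yl 4-(tert-butyldimethylsilyloxy)benzoate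
Conditions: IBX, 4-methoxypyridine N-oxide, DMSO, rt to 40 °C
Reagents that add atoms: none
Why: IBX dehydrogenation proceeds through the enol, and because C1 is quaternary the C10 ketone can enolise only towards C9, so the C8=C9 enone should form regiospecifically with loss of the C8 stereocentre.

Step 10
Reactants: 18 the C8=C9 enone
Product: 19 (1S,4R,5S,6S,10S)-4,10-dihydroxydauc-8-en-6-yl 4-(tert-butyldimethylsilyloxy)benzoate
Conditions: NaBH4, CeCl3·7H2O, MeOH, −78 °C
Reagents that add atoms: none
Why: In this Luche 1,2-reduction hydride should attack the C10 carbonyl from the face opposite the adjacent angular methyl group, giving the allylic alcohol with its hydroxyl cis to that methyl (10S).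

Step 11
Reactants: 19 the allylic alcohol; 20 angelic acid [(Z)-2-methylbut-2-enoic acid]
Product: 22 (1S,4R,5S,6S,10S)-4-hydroxy-10-[(Z)-2-methylbut-2-enoyloxy]dauc-8-en-6-yl 4-(tert-butyldimethylsilyloxy)benzoate, via mixed anhydride 21 (not isolated)
Conditions: 20, 2,4,6-trichlorobenzoyl chloride, Et3N, toluene, rt; then 19, 80 °C
Reagents that add atoms: none
Why: Yamaguchi esterification through the mixed anhydride should acylate the hindered allylic alcohol at the angeloyl carbonyl without isomerising the Z-alkene to the tiglate, and the tertiary hydroxyl stays free.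

Step 12
Reactants: 22 the silyl-protected diester
Product: 23 target, (1S,4R,5S,6S,10S)-4-hydroxy-10-[(Z)-2-methylbut-2-enoyloxy]dauc-8-en-6-yl 4-hydroxybenzoate
Conditions: Bu4NF, AcOH, THF, 0 °C
Reagents that add atoms: none
Why: Fluoride cleavage of the aryl silyl ether, buffered with acetic acid, should leave both esters and the Z-configured angelate untouched.

**Compound list**

1 | (S)-(+)-terpinen-4-ol | CC1=CC[C@](O)(C(C)C)CC1 | starting material
2 | secondary ozonide of 1 (1-methyl-4-(propan-2-yl)-7,8,9-trioxabicyclo[4.2.1]nonan-4-ol, carbinol centre as in 1) | CC12CC[C@@](O)(C(C)C)CC(OO1)O2 | intermediate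
3 | (S)-3-hydroxy-6-oxo-3-(propan-2-yl)heptanal | CC(=O)CC[C@@](CC=O)(O)C(C)C | intermediate
4 | (E)-1-bromoprop-1-ene | C/C=C/Br | starting material
5 | (5S,8E)-5,7-dihydroxy-5-(propan-2-yl)dec-8-en-2-one (C7 epimers) | CC(=O)CC[C@@](CC(O)/C=C/C)(O)C(C)C | intermediate
6 | (5S,8E)-5-hydroxy-5-(propan-2-yl)dec-8-ene-2,7-dione | CC(=O)CC[C@@](CC(=O)/C=C/C)(O)C(C)C | intermediate
7 | (4R)-2,2-di-tert-butyl-4-(3-oxobutyl)-4-(propan-2-yl)-6-[(E)-prop-1-en-1-yl]-4H-1,3,2-dioxasiline | CC(=O)CC[C@]1(C=C(/C=C/C)O[Si](C(C)(C)C)(C(C)(C)C)O1)C(C)C | intermediate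
8 | ethyl vinyl ether | C=COCC | starting material
9 | 1-ethoxyvinyllithium | [Li]C(=C)OCC | intermediate
10 | lithium alkoxide of the tertiary 2-ethoxyallylic carbinol (both carbinol epimers) | C=C(OCC)C(C)(O[Li])CC[C@]1(C=C(/C=C/C)O[Si](C(C)(C)C)(C(C)(C)C)O1)C(C)C | intermediate
11 | (4R)-2,2-di-tert-butyl-4-[4-ethoxy-3-methyl-3-(trimethylsilyloxy)pent-4-en-1-yl]-4-(propan-2-yl)-6-[(E)-prop-1-en-1-yl]-4H-1,3,2-dioxasiline (both epimers at the silyloxy carbon) | C=C(OCC)C(C)(O[Si](C)(C)C)CC[C@]1(C=C(/C=C/C)O[Si](C(C)(C)C)(C(C)(C)C)O1)C(C)C | intermediate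
12 | (1S,4R,5S,8R)-4,6-(di-tert-butylsilylenedioxy)dauc-6-en-10-one (trans-fused; 8-methyl as expected from the E-propenyl group) | O=C1C[C@@H](C)C=C3[C@@H]2[C@]1(C)CC[C@@]2(O[Si](C(C)(C)C)(C(C)(C)C)O3)C(C)C | intermediate
13 | (1S,4R,5R,8S)-4-hydroxydaucane-6,10-dione | O=C1C[C@@H](C)CC(=O)[C@@H]2[C@]1(C)CC[C@@]2(O)C(C)C | intermediate
14 | (1S,4R,5S,6S,8S)-4,6-dihydroxydaucan-10-one | O=C1C[C@@H](C)C[C@H](O)[C@@H]2[C@]1(C)CC[C@@]2(O)C(C)C | intermediate
15 | 4-(tert-butyldimethylsilyloxy)benzoic acid | CC(C)(C)[Si](C)(C)Oc1ccc(cc1)C(=O)O | starting material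
16 | O-acylisourea from 15 and DCC | CC(C)(C)[Si](C)(C)Oc1ccc(cc1)C(=O)OC(=NC1CCCCC1)NC1CCCCC1 | intermediate
17 | (1S,4R,5S,6S,8S)-4-hydroxy-10-oxodaucan-6-yl 4-(tert-butyldimethylsilyloxy)benzoate | O=C1C[C@@H](C)C[C@H](OC(=O)c3ccc(O[Si](C)(C)C(C)(C)C)cc3)[C@@H]2[C@]1(C)CC[C@@]2(O)C(C)C | intermediate
18 | (1S,4R,5S,6S)-4-hydroxy-10-oxodauc-8-en-6-yl 4-(tert-butyldimethylsilyloxy)benzoate | O=C1C=C(C)C[C@H](OC(=O)c3ccc(O[Si](C)(C)C(C)(C)C)cc3)[C@@H]2[C@]1(C)CC[C@@]2(O)C(C)C | intermediate
19 | (1S,4R,5S,6S,10S)-4,10-dihydroxydauc-8-en-6-yl 4-(tert-butyldimethylsilyloxy)benzoate | O[C@H]1C=C(C)C[C@H](OC(=O)c3ccc(O[Si](C)(C)C(C)(C)C)cc3)[C@@H]2[C@]1(C)CC[C@@]2(O)C(C)C | intermediate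
20 | angelic acid, (Z)-2-methylbut-2-enoic acid | C/C=C(/C)C(=O)O | starting material
21 | angelic 2,4,6-trichlorobenzoic mixed anhydride | C/C=C(/C)C(=O)OC(=O)c1c(Cl)cc(Cl)cc1Cl | intermediate
22 | (1S,4R,5S,6S,10S)-4-hydroxy-10-[(Z)-2-methylbut-2-enoyloxy]dauc-8-en-6-yl 4-(tert-butyldimethylsilyloxy)benzoate | C/C=C(/C)C(=O)O[C@H]1C=C(C)C[C@H](OC(=O)c3ccc(O[Si](C)(C)C(C)(C)C)cc3)[C@@H]2[C@]1(C)CC[C@@]2(O)C(C)C | intermediate
23 | target, [(3R,3aS,4S,8S,8aS)-3-hydroxy-4-(4-hydroxybenzoyloxy)-6,8a-dimethyl-3-(propan-2-yl)-1,2,3,3a,4,5,8,8a-octahydroazulen-8-yl] (Z)-2-methylbut-2-enoate | C/C=C(/C)C(=O)O[C@H]1C=C(C)C[C@H](OC(=O)c2ccc(O)cc2)[C@@H]2[C@]1(C)CC[C@@]2(O)C(C)C | target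

**Step count and risks**

Total steps: 12. Longest linear sequence: 12 steps, from 1 to 23.

Most likely to fail, step 6. What may go wrong: ionisation at the wrong site (the allylic C4–O bond of the dioxasiline) or acid-induced loss of the silyl dienol ether before cyclisation, five-membered (3+2) closure of the intermediate at C6, or a compact transition state that gives the cis ring fusion. The fallback makes the three-carbon partner as a vinyl gold carbenoid instead of a free alkoxyallyl cation, under neutral conditions and through a different selectivity-determining event. It sets out from 7: ethynylmagnesium bromide in THF should give the tertiary propargylic alcohol F1, and acetylation (Ac2O, DMAP, Et3N) the propargylic acetate F2. A monovalent gold catalyst, [(t-Bu)2(2-biphenylyl)P]Au(NCMe)SbF6 in CH2Cl2, should then trigger 1,2-acetoxy migration and (4+3) annulation of the gold-bound 2-acetoxyallyl unit with the same diene to give the tricyclic enol acetate F3. Methanolysis of the enol acetate (K2CO3, MeOH) comes back to the route at 12, which is treated with HF·pyridine as in step 6 to give 13.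

Second, step 7. What may go wrong: slow exchange of the hindered tertiary hydroxyl onto boron, so that non-directed hydride delivery from the opposite face, or reduction of the C10 ketone, competes. The fallback replaces the boron relay by a covalent silicon tether. It sets out from 13: chlorodiisopropylsilane and imidazole should give the C4 hydridosilyl ether F4. SnCl4-catalysed intramolecular hydrosilylation of the C6 ketone (CH2Cl2, −78 °C) delivers hydride from the same face and should give the cyclic 4,6-O-diisopropylsilylene acetal F5. HF·pyridine then releases the diol and comes back to the route at 14.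

Third, step 10. What may go wrong: poor facial selectivity of hydride addition to the C10 carbonyl of the flexible cycloheptenone, giving the C10 epimer. The fallback replaces substrate control by reagent control. It sets out from 18: Corey–Bakshi–Shibata reduction with BH3·SMe2 and the (R)-2-methyl-CBS-oxazaborolidine (quaternary C1 flank taken as the larger group, hydride delivered to the face anti to the angular methyl) should give 19 directly, where it comes back to the route; this fallback makes no new compound (F0).

Further compounds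
F1 | step 6 | tertiary propargylic alcohol from 7 (both carbinol epimers) | C#CC(C)(O)CC[C@]1(C=C(/C=C/C)O[Si](C(C)(C)C)(C(C)(C)C)O1)C(C)C
F2 | step 6 | tertiary propargylic acetate (both epimers) | C#CC(C)(OC(C)=O)CC[C@]1(C=C(/C=C/C)O[Si](C(C)(C)C)(C(C)(C)C)O1)C(C)C
F3 | step 6 | tricyclic enol acetate, 10-acetoxy-4,6-(di-tert-butylsilylenedioxy)dauca-6,9-diene | CC(=O)OC1=C[C@@H](C)C=C3[C@@H]2[C@]1(C)CC[C@@]2(O[Si](C(C)(C)C)(C(C)(C)C)O3)C(C)C
F4 | step 7 | C4 diisopropylsilyl (Si–H) ether of 13 | O=C1C[C@@H](C)CC(=O)[C@@H]2[C@]1(C)CC[C@@]2(O[SiH](C(C)C)C(C)C)C(C)C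
F5 | step 7 | 4,6-O-diisopropylsilylene acetal of 14 | O=C1C[C@@H](C)C[C@H]3[C@@H]2[C@]1(C)CC[C@@]2(O[Si](C(C)C)(C(C)C)O3)C(C)C
F0 | step 10 | none | none
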